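**Retrosynthetic overview**

- The target is traced back to a bridged 9,12-δ-lactone carrying a free 6-hydroxyl; transfer of the acyl carbon from O9 to O6 gives the 6,12-γ-lactone and frees the 9-hydroxyl.
- The bridged lactone comes from closure of the C6–C7 bond, the bond that germacrene biosynthesis closes (farnesyl C1–C10). An enal at C6 is attacked by a 2-carbonyl allylboron unit held in the δ-lactone, so the ten-membered ring forms first and the γ-lactone second.
- The cyclization substrate comes from esterification of O8 with (R)-(2-methyloxiran-2-yl)acetic acid (from 3-methylbut-3-en-1-ol) and oxidation at C6.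
- The δ-lactone (a temporary tether that masks O9 and fixes the alkene geometry) comes from ring-closing metathesis of an O9 2-(bromomethyl)acrylate; the anti-8,9-diol unit comes from a catalytic asymmetric anti-silyloxyallylboration of a (Z)-2-methyl enal.
- The (Z)-enal comes from geraniol by ozonolysis, Z-iodo-olefination and formylation. Ring order: auxiliary δ-lactone, then the carbocycle, then the γ-lactone (the δ-lactone is consumed).

Note: C1–C15 are germacrane positions (C6 and C7 are the carbons joined in the ring closure; C12 is the lactone carbonyl).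

Step 11 is written for the ligand enantiomer that delivers the (R)-epoxide; the sense is checked in the first run.

**Route**

Step 1
Reactants: 1 geraniol
Product: 2 tert-butyl{[(2E)-3,7-dimethylocta-2,6-dien-1-yl]oxy}dimethylsilane
Conditions: TBSCl, imidazole, DMF, 0 °C to rt
Reagents that add atoms: tert-butyldimethylsilyl chloride, CC(C)(C)[Si](C)(C)Cl
Why: Standard silyl ether formation on the primary allylic alcohol masks the future C6 oxygen and creates no stereocentre.

Step 2
Reactants: 2 tert-butyl{[(2E)-3,7-dimethylocta-2,6-dien-1-yl]oxy}dimethylsilane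
Product: 4 (4E)-6-[(tert-butyldimethylsilyl)oxy]-4-methylhex-4-enal, via ozonide 3 (not isolated)
Conditions: O3 (1.0 equiv), CH2Cl2, −78 °C; then Me2S, −78 °C to rt
Reagents that add atoms: ozone, [O-][O+]=O
Why: Ozonolysis with one equivalent of ozone cleaves the remote, more electron-rich trisubstituted alkene faster than the alkene next to the silyloxy group, and Me2S reduces the ozonide to the aldehyde while the (E)-alkene (future C4=C5) is kept.

Step 3
Reactants: 4 (4E)-6-[(tert-butyldimethylsilyl)oxy]-4-methylhex-4-enal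
Product: 5 tert-butyl{[(2E,6Z)-7-iodo-3-methylocta-2,6-dien-1-yl]oxy}dimethylsilane
Conditions: EtPPh3I, n-BuLi, THF, rt; I2, −78 °C; NaN(SiMe3)2, −20 °C; then 4, −78 °C
Reagents that add atoms: ethyltriphenylphosphonium iodide, CC[P+](c1ccccc1)(c1ccccc1)c1ccccc1.[I-]; iodine, II
Why: The Stork–Zhao-type Wittig iodo-olefination with the α-iodoethylidene ylide is kinetically Z-selective (iodine cis to the chain), which fixes the later C1=C10 Z geometry.

Step 4
Reactants: 5 tert-butyl{[(2E,6Z)-7-iodo-3-methylocta-2,6-dien-1-yl]oxy}dimethylsilane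
Product: 8 (2Z,6E)-8-[(tert-butyldimethylsilyl)oxy]-2,6-dimethylocta-2,6-dienal, via alkenyllithium 6 (not isolated), via lithium hemiaminolate 7 (not isolated)
Conditions: t-BuLi (2.1 equiv), Et2O, −78 °C; DMF, −78 °C; H2O
Reagents that add atoms: N,N-dimethylformamide, CN(C)C=O
Why: Iodine–lithium exchange proceeds with retention of alkene geometry and Bouveault-type formylation with DMF gives the (Z)-2-methyl enal (C9 aldehyde cis to C2).

Step 5
Reactants: 9 tert-butyldimethyl{[(2E)-3-(4,4,5,5-tetramethyl-1,3,2-dioxaborolan-2-yl)prop-2-en-1-yl]oxy}silane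
Product: 10 tert-butyldimethyl{[(1E)-3-(4,4,5,5-tetramethyl-1,3,2-dioxaborolan-2-yl)prop-1-en-1-yl]oxy}silane
Conditions: [Ir(cod)(PPh2Me)2]PF6 (3 mol %, activated with H2), THF, rt
Reagents that add atoms: none
Why: Iridium-catalysed alkene isomerization of the allyl silyl ether moves the double bond into conjugation with oxygen and gives the (E)-silyl enol ether, that is the (E)-γ-silyloxyallylboronate.

Step 6
Reactants: 8 (2Z,6E)-8-[(tert-butyldimethylsilyl)oxy]-2,6-dimethylocta-2,6-dienal; 10 tert-butyldimethyl{[(1E)-3-(4,4,5,5-tetramethyl-1,3,2-dioxaborolan-2-yl)prop-1-en-1-yl]oxy}silane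
Product: 12 (3S,4R,5Z,9E)-3,11-bis[(tert-butyldimethylsilyl)oxy]-5,9-dimethylundeca-1,5,9-trien-4-ol, via pinacol borate ester 11 (not isolated)
Conditions: (S)-TRIP [(S)-3,3'-bis(2,4,6-triisopropylphenyl)-1,1'-binaphthyl-2,2'-diyl hydrogen phosphate] (5 mol %), 4 Å MS, toluene, −30 °C; then aq. NaHCO3
Reagents that add atoms: none
Why: Chiral phosphoric acid-catalysed allylboration runs through a closed chair (Zimmerman–Traxler) transition state, so the (E)-reagent gives the anti silyloxy alcohol, and (S)-TRIP (mirror image of the (R)-TRIP/Re-face precedent with benzaldehyde) directs attack to the Si face, setting C9 as R and C8 as S.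

Step 7
Reactants: 12 (3S,4R,5Z,9E)-3,11-bis[(tert-butyldimethylsilyl)oxy]-5,9-dimethylundeca-1,5,9-trien-4-ol; 13 2-(bromomethyl)prop-2-enoic acid
Product: 14 (3S,4R,5Z,9E)-3,11-bis[(tert-butyldimethylsilyl)oxy]-5,9-dimethylundeca-1,5,9-trien-4-yl 2-(bromomethyl)prop-2-enoate
Conditions: DIC, DMAP (10 mol %), CH2Cl2, 0 °C
Reagents that add atoms: none
Why: Steglich esterification of the only free hydroxyl (O9) brings in C11, C12 and C13 without touching a stereocentre, and low temperature with catalytic DMAP limits attack on the allylic bromide.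

Step 8
Reactants: 14 (3S,4R,5Z,9E)-3,11-bis[(tert-butyldimethylsilyl)oxy]-5,9-dimethylundeca-1,5,9-trien-4-yl 2-(bromomethyl)prop-2-enoate
Product: 15 (5S,6R)-3-(bromomethyl)-5-[(tert-butyldimethylsilyl)oxy]-6-{(2Z,6E)-8-[(tert-butyldimethylsilyl)oxy]-6-methylocta-2,6-dien-2-yl}-5,6-dihydro-2H-pyran-2-one
Conditions: second-generation Hoveyda–Grubbs catalyst RuCl2(H2IMes)(=CHC6H4-2-O-i-Pr) (10 mol %), toluene (5 mM), 80 °C
Reagents that add atoms: none
Why: Ring-closing metathesis between the terminal vinyl group and the 1,1-disubstituted acrylate closes the six-membered unsaturated lactone (forming C7=C11 with C8 necessarily cis to the carbonyl), while the two trisubstituted chain alkenes are inert.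

Step 9
Reactants: 15 (5S,6R)-3-(bromomethyl)-5-[(tert-butyldimethylsilyl)oxy]-6-{(2Z,6E)-8-[(tert-butyldimethylsilyl)oxy]-6-methylocta-2,6-dien-2-yl}-5,6-dihydro-2H-pyran-2-one
Product: 16 (5S,6R)-3-(bromomethyl)-5-hydroxy-6-[(2Z,6E)-8-hydroxy-6-methylocta-2,6-dien-2-yl]-5,6-dihydro-2H-pyran-2-one
Conditions: 48% aq. HF, MeCN, 0 °C to rt
Reagents that add atoms: none
Why: Acidic fluoride desilylation removes both silyl ethers without a nucleophilic amine, so the allylic bromide, the lactone and the alkenes survive.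

Step 10
Reactants: 16 (5S,6R)-3-(bromomethyl)-5-hydroxy-6-[(2Z,6E)-8-hydroxy-6-methylocta-2,6-dien-2-yl]-5,6-dihydro-2H-pyran-2-one
Product: 17 (2E,6Z)-7-[(2R,3S)-5-(bromomethyl)-3-hydroxy-6-oxo-3,6-dihydro-2H-pyran-2-yl]-3-methylocta-2,6-dienal
Conditions: TEMPO (10 mol %), PhI(OAc)2 (1.1 equiv), CH2Cl2, rt
Reagents that add atoms: none
Why: The TEMPO/PhI(OAc)2 oxidation is selective for the primary allylic alcohol over the hindered secondary one and gives the (E)-enal at C6 without alkene isomerization.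

Step 11
Reactants: 18 3-methylbut-3-en-1-ol
Product: 19 2-[(2R)-2-methyloxiran-2-yl]ethan-1-ol
Conditions: Hf(Ot-Bu)4 (2 mol %), bishydroxamic acid ligand [N,N'-dihydroxy-N,N'-bis(2,2-diarylacetyl)-trans-cyclohexane-1,2-diamine] (2.4 mol %, enantiomer giving 19), cumene hydroperoxide, DMPU, 4 Å MS, toluene, 0 °C
Reagents that add atoms: cumene hydroperoxide, CC(C)(OO)c1ccccc1
Why: Hydroxyl-directed catalytic asymmetric epoxidation of a homoallylic alcohol (Yamamoto-type hafnium–bishydroxamic acid catalyst) delivers oxygen to one face of the 1,1-disubstituted alkene and sets the quaternary epoxide carbon as R.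

Step 12
Reactants: 19 2-[(2R)-2-methyloxiran-2-yl]ethan-1-ol
Product: 20 [(2R)-2-methyloxiran-2-yl]acetic acid
Conditions: TEMPO (20 mol %), PhI(OAc)2 (2.2 equiv), MeCN/H2O (1:1), rt
Reagents that add atoms: water, O
Why: The TEMPO/PhI(OAc)2 oxidation in aqueous acetonitrile takes the primary alcohol through the aldehyde hydrate to the acid under near-neutral conditions that leave the epoxide and its stereocentre intact.

Step 13
Reactants: 17 (2E,6Z)-7-[(2R,3S)-5-(bromomethyl)-3-hydroxy-6-oxo-3,6-dihydro-2H-pyran-2-yl]-3-methylocta-2,6-dienal; 20 [(2R)-2-methyloxiran-2-yl]acetic acid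
Product: 21 (2R,3S)-5-(bromomethyl)-2-[(2Z,6E)-6-methyl-8-oxoocta-2,6-dien-2-yl]-6-oxo-3,6-dihydro-2H-pyran-3-yl [(2R)-2-methyloxiran-2-yl]acetate
Conditions: DIC, DMAP (10 mol %), CH2Cl2, −20 to 0 °C
Reagents that add atoms: none
Why: Steglich esterification of the single free hydroxyl (O8, with O9 held in the lactone) installs the side chain regiospecifically, and low temperature with catalytic DMAP suppresses base-induced opening of the β,γ-epoxy acid.

Step 14
Reactants: 21 (2R,3S)-5-(bromomethyl)-2-[(2Z,6E)-6-methyl-8-oxoocta-2,6-dien-2-yl]-6-oxo-3,6-dihydro-2H-pyran-3-yl [(2R)-2-methyloxiran-2-yl]acetate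
Product: 25 (3aS,4S,5R,6Z,10E,11aR)-5-hydroxy-6,10-dimethyl-3-methylidene-2-oxo-2,3,3a,4,5,8,9,11a-octahydrocyclodeca[b]furan-4-yl [(2R)-2-methyloxiran-2-yl]acetate (target CNP0284481.1), via allylboronate 22 (not isolated), via bridged borate 23 (not isolated), via bridged hydroxy lactone 24 (not isolated)
Conditions: Pd2(dba)3 (5 mol %), B2pin2 (1.1 equiv), THF (0.05 M), 40 °C; then toluene (to 2 mM), 80 °C; then pH 7 phosphate buffer, SiO2, rt
Reagents that add atoms: none
Why: Proposed new method: palladium-catalysed borylation of the allylic bromide (known for allylic halides with B2pin2) gives the 2-carbonyl allylboronate 22, whose alkene is locked by the lactone ring with C8 cis to the carbonyl, so that intramolecular allylboration of the tethered enal through a closed chair transition state forms the C6–C7 bond with the anti relationship (6R) on the face of C7 that is reached from the C9 side chain and lies opposite the C8 acyloxy group (7S), after which the C6 hydroxyl freed on work-up attacks the strained bridged δ-lactone and moves the acyl carbon from O9 to O6 (γ-lactone favoured over δ-lactone), releasing the C9 hydroxyl; the closest known reactions are the one-pot borylation/allylboration/lactonization of Baylis–Hillman acetates with aldehydes and the chromium-mediated ten-membered closure of costunolide-type lactones, and boron is chosen over zinc, indium or chromium because a neutral allylboronate does not undergo 1,4-elimination of the C8 ester.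

**Compound list**

1 | geraniol, (2E)-3,7-dimethylocta-2,6-dien-1-ol | CC(C)=CCC/C(C)=C/CO | starting material
2 | tert-butyl{[(2E)-3,7-dimethylocta-2,6-dien-1-yl]oxy}dimethylsilane | CC(C)=CCC/C(C)=C/CO[Si](C)(C)C(C)(C)C | intermediate
3 | ozonide of 2 at the terminal alkene, 3-{(3E)-5-[(tert-butyldimethylsilyl)oxy]-3-methylpent-3-en-1-yl}-5,5-dimethyl-1,2,4-trioxolane (not isolated) | CC1(C)OOC(CC/C(C)=C/CO[Si](C)(C)C(C)(C)C)O1 | intermediate
4 | (4E)-6-[(tert-butyldimethylsilyl)oxy]-4-methylhex-4-enal | O=CCC/C(C)=C/CO[Si](C)(C)C(C)(C)C | intermediate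
5 | tert-butyl{[(2E,6Z)-7-iodo-3-methylocta-2,6-dien-1-yl]oxy}dimethylsilane | C/C(I)=C/CC/C(C)=C/CO[Si](C)(C)C(C)(C)C | intermediate
6 | alkenyllithium from 5, lithium in place of iodine with the alkene geometry kept (not isolated) | C/C([Li])=C/CC/C(C)=C/CO[Si](C)(C)C(C)(C)C | intermediate
7 | lithium (2Z,6E)-8-[(tert-butyldimethylsilyl)oxy]-1-(dimethylamino)-2,6-dimethylocta-2,6-dien-1-olate (not isolated) | C/C(C([O-])N(C)C)=C/CC/C(C)=C/CO[Si](C)(C)C(C)(C)C.[Li+] | intermediate
8 | (2Z,6E)-8-[(tert-butyldimethylsilyl)oxy]-2,6-dimethylocta-2,6-dienal | C/C(C=O)=C/CC/C(C)=C/CO[Si](C)(C)C(C)(C)C | intermediate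
9 | tert-butyldimethyl{[(2E)-3-(4,4,5,5-tetramethyl-1,3,2-dioxaborolan-2-yl)prop-2-en-1-yl]oxy}silane | CC(C)(C)[Si](C)(C)OC/C=C/B1OC(C)(C)C(C)(C)O1 | starting material
10 | tert-butyldimethyl{[(1E)-3-(4,4,5,5-tetramethyl-1,3,2-dioxaborolan-2-yl)prop-1-en-1-yl]oxy}silane | CC(C)(C)[Si](C)(C)O/C=C/CB1OC(C)(C)C(C)(C)O1 | intermediate
11 | pinacol borate ester of 12, O4-boryl derivative (not isolated) | CC(C)(C)[Si](C)(C)OC/C=C(\C)CC/C=C(/C)[C@@H](OB1OC(C)(C)C(C)(C)O1)[C@@H](O[Si](C)(C)C(C)(C)C)C=C | intermediate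
12 | (3S,4R,5Z,9E)-3,11-bis[(tert-butyldimethylsilyl)oxy]-5,9-dimethylundeca-1,5,9-trien-4-ol | CC(C)(C)[Si](C)(C)OC/C=C(\C)CC/C=C(/C)[C@@H](O)[C@@H](O[Si](C)(C)C(C)(C)C)C=C | intermediate
13 | 2-(bromomethyl)prop-2-enoic acid | C=C(CBr)C(=O)O | starting material
14 | (3S,4R,5Z,9E)-3,11-bis[(tert-butyldimethylsilyl)oxy]-5,9-dimethylundeca-1,5,9-trien-4-yl 2-(bromomethyl)prop-2-enoate | CC(C)(C)[Si](C)(C)OC/C=C(\C)CC/C=C(/C)[C@@H](OC(=O)C(=C)CBr)[C@@H](O[Si](C)(C)C(C)(C)C)C=C | intermediate
15 | (5S,6R)-3-(bromomethyl)-5-[(tert-butyldimethylsilyl)oxy]-6-{(2Z,6E)-8-[(tert-butyldimethylsilyl)oxy]-6-methylocta-2,6-dien-2-yl}-5,6-dihydro-2H-pyran-2-one | CC(C)(C)[Si](C)(C)OC/C=C(\C)CC/C=C(/C)[C@H]1OC(=O)C(CBr)=C[C@@H]1O[Si](C)(C)C(C)(C)C | intermediate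
16 | (5S,6R)-3-(bromomethyl)-5-hydroxy-6-[(2Z,6E)-8-hydroxy-6-methylocta-2,6-dien-2-yl]-5,6-dihydro-2H-pyran-2-one | OC/C=C(\C)CC/C=C(/C)[C@H]1OC(=O)C(CBr)=C[C@@H]1O | intermediate
17 | (2E,6Z)-7-[(2R,3S)-5-(bromomethyl)-3-hydroxy-6-oxo-3,6-dihydro-2H-pyran-2-yl]-3-methylocta-2,6-dienal | O=C/C=C(\C)CC/C=C(/C)[C@H]1OC(=O)C(CBr)=C[C@@H]1O | intermediate
18 | 3-methylbut-3-en-1-ol | C=C(C)CCO | starting material
19 | 2-[(2R)-2-methyloxiran-2-yl]ethan-1-ol | OCC[C@]1(C)CO1 | intermediate
20 | [(2R)-2-methyloxiran-2-yl]acetic acid | OC(=O)C[C@]1(C)CO1 | intermediate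
21 | (2R,3S)-5-(bromomethyl)-2-[(2Z,6E)-6-methyl-8-oxoocta-2,6-dien-2-yl]-6-oxo-3,6-dihydro-2H-pyran-3-yl [(2R)-2-methyloxiran-2-yl]acetate | O=C/C=C(\C)CC/C=C(/C)[C@H]1OC(=O)C(CBr)=C[C@@H]1OC(=O)C[C@]2(C)CO2 | intermediate
22 | allylboronate from 21, pinacolboryl in place of bromine (not isolated) | O=C/C=C(\C)CC/C=C(/C)[C@H]1OC(=O)C(CB2OC(C)(C)C(C)(C)O2)=C[C@@H]1OC(=O)C[C@]3(C)CO3 | intermediate
23 | 6-O-pinacolboryl derivative of 24 (not isolated) | C=C1C(=O)O[C@H]2[C@@H](OC(=O)C[C@]3(C)CO3)[C@@H]1[C@H](OB4OC(C)(C)C(C)(C)O4)/C=C(\C)CC/C=C2/C | intermediate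
24 | (6R,7S,8S,9R)-6-hydroxy-8-{[(2R)-2-methyloxiran-2-yl]acetoxy}-1(10)Z,4E-germacra-1(10),4,11(13)-trien-12,9-olide, the bridged δ-lactone (not isolated) | C=C1C(=O)O[C@H]2[C@@H](OC(=O)C[C@]3(C)CO3)[C@@H]1[C@H](O)/C=C(\C)CC/C=C2/C | intermediate
25 | (3aS,4S,5R,6Z,10E,11aR)-5-hydroxy-6,10-dimethyl-3-methylidene-2-oxo-2,3,3a,4,5,8,9,11a-octahydrocyclodeca[b]furan-4-yl [(2R)-2-methyloxiran-2-yl]acetate, CNP0284481.1 | C=C1C(=O)O[C@@H]2/C=C(\C)CC/C=C(/C)[C@@H](O)[C@@H](OC(=O)C[C@]3(C)CO3)[C@@H]12 | target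

**Step count and risks**

Total step count: 14. Longest linear sequence: 11 steps (steps 1–4, 6–10, 13 and 14, from geraniol 1 to 25).

The three steps most likely to fail:

**Step 14.** The borylation must outrun palladium ionization of the C8 allylic ester, the bridged transition state must be reachable at high dilution, and the aldehyde face must follow the chair model. The fallback leaves the boron manifold for a Barbier-type organochromium closure. It sets out from 21 and comes back at 24, which rearranges to 25 as in step 14. Compound 21 is added slowly to CrCl2 (8 equiv) in THF/DMF at rt (final 2 mM). Divalent chromium converts the allylic bromide into the allylchromium dichloride F1. This adds to the aldehyde in the Nozaki–Hiyama–Kishi sense, which is stereoconvergent and anti-selective whatever the allyl geometry, and gives the chromium alkoxide of the bridged hydroxy lactone F2. Aqueous work-up gives 24. The price is a possible 1,4-elimination of the C8 ester, which the boron route avoids.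

**Step 6.** The acid catalyst may isomerize the labile (Z)-enal, or the selectivity may be poor with this silyloxy reagent. The fallback forms the C9–C10 bond instead of the C8–C9 bond and takes C8 from the chiral pool. It sets out from 5 and comes back at 12. Commercial (2S)-but-3-ene-1,2-diol is silylated (TBSCl, imidazole) to (3S)-3,4-bis[(tert-butyldimethylsilyl)oxy]but-1-ene F3. The primary silyl ether is cleaved (HF·pyridine, pyridine, THF, 0 °C) to (2S)-2-[(tert-butyldimethylsilyl)oxy]but-3-en-1-ol F4. Dess–Martin oxidation gives (2S)-2-[(tert-butyldimethylsilyl)oxy]but-3-enal F5. Compound 5 is lithiated to 6 as in step 4 and added to F5 at −78 °C. Felkin–Anh addition anti to the non-chelating silyloxy group gives 12 after removal of the minor syn isomer.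

**Step 3.** The iodo-olefination often gives modest yield and Z/E ratio. The fallback replaces it with a phosphonate olefination and a redox adjustment. It sets out from 4 and comes back at 8. Still–Gennari olefination of 4 with ethyl 2-[bis(2,2,2-trifluoroethoxy)phosphoryl]propanoate (KN(SiMe3)2, 18-crown-6, THF, −78 °C) gives ethyl (2Z,6E)-8-[(tert-butyldimethylsilyl)oxy]-2,6-dimethylocta-2,6-dienoate F6. Reduction with i-Bu2AlH (CH2Cl2, −78 °C) gives (2Z,6E)-8-[(tert-butyldimethylsilyl)oxy]-2,6-dimethylocta-2,6-dien-1-ol F7. Oxidation with MnO2 (CH2Cl2, rt) gives 8.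

**Further compounds**

F1 | step 14 | allylchromium dichloride from 21, dichlorochromio in place of bromine | O=C/C=C(\C)CC/C=C(/C)[C@H]1OC(=O)C(C[Cr](Cl)Cl)=C[C@@H]1OC(=O)C[C@]2(C)CO2
F2 | step 14 | chromium alkoxide of 24, 6-O-dichlorochromio derivative | C=C1C(=O)O[C@H]2[C@@H](OC(=O)C[C@]3(C)CO3)[C@@H]1[C@H](O[Cr](Cl)Cl)/C=C(\C)CC/C=C2/C
F3 | step 6 | (3S)-3,4-bis[(tert-butyldimethylsilyl)oxy]but-1-ene | CC(C)(C)[Si](C)(C)OC[C@@H](O[Si](C)(C)C(C)(C)C)C=C
F4 | step 6 | (2S)-2-[(tert-butyldimethylsilyl)oxy]but-3-en-1-ol | OC[C@@H](O[Si](C)(C)C(C)(C)C)C=C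
F5 | step 6 | (2S)-2-[(tert-butyldimethylsilyl)oxy]but-3-enal | O=C[C@@H](O[Si](C)(C)C(C)(C)C)C=C
F6 | step 3 | ethyl (2Z,6E)-8-[(tert-butyldimethylsilyl)oxy]-2,6-dimethylocta-2,6-dienoate | C/C(C(=O)OCC)=C/CC/C(C)=C/CO[Si](C)(C)C(C)(C)C
F7 | step 3 | (2Z,6E)-8-[(tert-butyldimethylsilyl)oxy]-2,6-dimethylocta-2,6-dien-1-ol | C/C(CO)=C/CC/C(C)=C/CO[Si](C)(C)C(C)(C)C
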